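**Strategy.** The C4 methyl and the C3 hemiketal hydroxyl of the lactone ring (isochroman-1-one numbering) are treated as water added across the C3–CH2 bond of a cyclopropane fused at C3–C4. That cyclopropane is made by a ligand-controlled, hydroxyl-directed Simmons–Smith methylenation of the C3=C4 enol-lactone bond of a planar, achiral 3-(hydroxymethyl)isocoumarin (8-OBn, 6-OMe, 5-Me), which sets C4 and closes the three-membered ring in one operation. The isocoumarin comes from a laterally lithiated toluate and a silyloxyacetic N-methoxy-N-methylamide. Acylation of the primary alcohol with the second aryl acid, acid opening of the cyclopropane and hydrogenolysis finish the route; both aryl halves derive from one formylated 4,5-dimethylresorcinol.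

Key step: step 11

Numbering: positions are numbered as in isochroman-1-one (C1 lactone carbonyl, O2, C3, C4, C4a–C8a). The target is (3R,4S); the cyclopropane of the key step is (3S,4S).

Assumption: the C3 hemiketal is configurationally mobile (ring–chain equilibrium with the open keto acid), so the route controls only C4 and relies on the 3R anomer, with the hydroxyl trans to the C4 methyl, being the stable one.

**Route**

Step 1
Reactants: 1 4,5-dimethylresorcinol
Product: 3 2,4-dihydroxy-5,6-dimethylbenzaldehyde, via aryl iminium chloride 2 (not isolated)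
Conditions: POCl3, DMF, MeCN, 0 °C → rt; then H2O, 50 °C
Reagents that add atoms: N,N-dimethylformamide CN(C)C=O; water O
Why: Vilsmeier–Haack formylation, in which the chloroiminium electrophile attacks C6 (para to one hydroxyl, ortho to the other) in preference to the crowded position between the two hydroxyls, as with orcinol, and the iminium salt is hydrolysed on aqueous work-up.

Step 2
Reactants: 3 2,4-dihydroxy-5,6-dimethylbenzaldehyde
Product: 4 2-hydroxy-4-methoxy-5,6-dimethylbenzaldehyde
Conditions: MeI (1.05 equiv), K2CO3 (1.0 equiv), acetone, rt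
Reagents that add atoms: iodomethane CI
Why: Williamson etherification with limiting mild base should alkylate only the 4-hydroxyl (para to the formyl group, more acidic and unchelated), since the 2-hydroxyl is held in a hydrogen bond to the aldehyde.

Step 3
Reactants: 4 2-hydroxy-4-methoxy-5,6-dimethylbenzaldehyde
Product: 5 2-(benzyloxy)-4-methoxy-5,6-dimethylbenzaldehyde
Conditions: BnBr, K2CO3, DMF, 60 °C
Reagents that add atoms: benzyl bromide BrCc1ccccc1
Why: Williamson etherification of the remaining chelated phenol under more forcing conditions installs a group that tolerates the organolithium, sulfonic acid and zinc carbenoid steps and leaves only in the final hydrogenolysis.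

Step 4
Reactants: 5 2-(benzyloxy)-4-methoxy-5,6-dimethylbenzaldehyde
Product: 6 2-(benzyloxy)-4-methoxy-5,6-dimethylbenzoic acid
Conditions: NaClO2, NaH2PO4, 2-methyl-2-butene, t-BuOH/H2O, rt
Reagents that add atoms: sodium chlorite [Na+].[O-]Cl=O
Why: Pinnick oxidation converts the hindered, electron-rich aldehyde into the acid under buffered conditions while the alkene scavenger traps hypochlorous acid before it can chlorinate the arene.

Step 5
Reactants: 6 2-(benzyloxy)-4-methoxy-5,6-dimethylbenzoic acid
Product: 7 methyl 2-(benzyloxy)-4-methoxy-5,6-dimethylbenzoate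
Conditions: MeI, K2CO3, DMF, rt
Reagents that add atoms: iodomethane CI
Why: Carboxylate O-alkylation (SN2 at iodomethane) esterifies the 2,6-disubstituted acid without needing attack at its shielded carbonyl carbon.

Step 6
Reactants: 8 methyl glycolate
Product: 9 methyl 2-[(tert-butyldiphenylsilyl)oxy]acetate
Conditions: TBDPSCl, imidazole, DMF, rt
Reagents that add atoms: tert-butyl(chloro)diphenylsilane CC(C)(C)[Si](Cl)(c1ccccc1)c1ccccc1
Why: Imidazole-promoted silylation of the primary hydroxyl gives a silyl ether chosen because it should withstand the organolithium of step 8 and the anhydrous sulfonic acid of step 9.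

Step 7
Reactants: 9 methyl 2-[(tert-butyldiphenylsilyl)oxy]acetate
Product: 10 2-[(tert-butyldiphenylsilyl)oxy]-N-methoxy-N-methylacetamide
Conditions: MeNH(OMe)·HCl, i-PrMgCl, THF, −20 → 0 °C
Reagents that add atoms: N,O-dimethylhydroxylamine hydrochloride CNOC.Cl
Why: Aminolysis of the ester by the chloromagnesium amide of N,O-dimethylhydroxylamine (Weinreb amide formation) proceeds at low temperature without touching the silyl ether.

Step 8
Reactants: 7 methyl 2-(benzyloxy)-4-methoxy-5,6-dimethylbenzoate; 10 2-[(tert-butyldiphenylsilyl)oxy]-N-methoxy-N-methylacetamide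
Product: 13 methyl 6-(benzyloxy)-2-{3-[(tert-butyldiphenylsilyl)oxy]-2-oxopropyl}-4-methoxy-3-methylbenzoate, via benzylic lithium species 11 (not isolated), via lithium hemiaminal adduct 12 (not isolated)
Conditions: LiN(i-Pr)2 (1.2 equiv), THF, −78 °C; then 10, −78 → −40 °C; aq. NH4Cl
Reagents that add atoms: none
Why: Lateral lithiation of the ortho-toluate (only the 6-methyl group is conjugated with the ester, so only it is deprotonated) followed by Weinreb ketone synthesis, in which the chelated tetrahedral adduct persists until work-up and so prevents over-addition.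

Step 9
Reactants: 13 methyl 6-(benzyloxy)-2-{3-[(tert-butyldiphenylsilyl)oxy]-2-oxopropyl}-4-methoxy-3-methylbenzoate
Product: 14 8-(benzyloxy)-3-{[(tert-butyldiphenylsilyl)oxy]methyl}-6-methoxy-5-methylisocoumarin
Conditions: p-TsOH·H2O (0.1 equiv), toluene, 90 °C, 4 Å MS
Reagents that add atoms: none
Why: Acid-catalysed enol-lactonisation, in which the enol oxygen of the benzyl ketone attacks the neighbouring ester carbonyl (6-exo-trig) and methanol is lost to give the conjugated isocoumarin; acid is preferred to base because an enolate could undergo Claisen-type C-acylation to a naphthalenediol.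

Step 10
Reactants: 14 8-(benzyloxy)-3-{[(tert-butyldiphenylsilyl)oxy]methyl}-6-methoxy-5-methylisocoumarin
Product: 15 8-(benzyloxy)-3-(hydroxymethyl)-6-methoxy-5-methylisocoumarin
Conditions: TBAF, AcOH, THF, 0 °C → rt
Reagents that add atoms: none
Why: Fluoride-mediated desilylation frees the directing hydroxyl, and the acetic acid buffer protonates the alkoxide before it can attack the lactone carbonyl.

Step 11
Reactants: 15 8-(benzyloxy)-3-(hydroxymethyl)-6-methoxy-5-methylisocoumarin; 16 diiodomethane
Product: 19 (3S,4S)-8-(benzyloxy)-3-(hydroxymethyl)-6-methoxy-5-methyl-3,4-methano-3,4-dihydroisocoumarin (cyclopropane cis-fused to the lactone, methano carbon on the face of the future C4 methyl), via iodomethylzinc alkoxide 17 (not isolated), via cyclopropyl zinc alkoxide 18 (not isolated)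
Conditions: Et2Zn (2.2 equiv), CH2I2 (4.4 equiv), DME (2.2 equiv), CH2Cl2, −10 °C; then 15 and (4S,5S)-2-butyl-N,N,N′,N′-tetramethyl-1,3,2-dioxaborolane-4,5-dicarboxamide (1.2 equiv), −10 °C → rt; aq. NH4Cl, then diethanolamine
Reagents that add atoms: diiodomethane ICI
Why: Proposed new method: the zinc alkoxide of the C3 hydroxymethyl group binds the boron of the dioxaborolane, an amide carbonyl of the ligand holds a second Zn(CH2I)2, and that carbenoid transfers CH2 to one face of the C3=C4 enol-lactone bond through a concerted butterfly transition state in which the C3–CH2 and C4–CH2 bonds form together. The closest known chemistry is the dioxaborolane-controlled Simmons–Smith cyclopropanation of (E)-allylic alcohols, together with zinc-carbenoid cyclopropanation of enol esters; an enol-lactone bond inside an isocoumarin has not been used with this ligand system, but it is an O-substituted styrene-type alkene, nucleophilic at C4, with its hydroxymethyl group in the allylic position. The three-membered ring closes in a single suprafacial [2+1] addition, so its fusion to the lactone ring can only be cis. C3 and C4 are set together by the ligand, their relative configuration being fixed by the syn addition; the (4S,5S)-ligand (mirror image of the one that turns (E)-cinnamyl alcohol into the (1S,2S)-cyclopropylmethanol) is chosen because superimposing CH2OH and the trans-disposed aryl carbon C4a of 15 on cinnamyl alcohol places the methylene on the face that later carries the C4 methyl, which should give the (3S,4S)-product. The step needs facial (enantio) selectivity and chemoselectivity for C3=C4 over the arenes; both rest on the single free hydroxyl, the only anchor for boron, and on the planarity of the achiral isocoumarin, whose two faces are otherwise equivalent.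

Step 12
Reactants: 3 2,4-dihydroxy-5,6-dimethylbenzaldehyde
Product: 20 2,4-bis(benzyloxy)-5,6-dimethylbenzaldehyde
Conditions: BnBr (2.5 equiv), K2CO3, DMF, 60 °C
Reagents that add atoms: benzyl bromide BrCc1ccccc1
Why: Double Williamson etherification with excess benzyl bromide protects both phenols of the second aryl unit as groups that leave in the final hydrogenolysis.

Step 13
Reactants: 20 2,4-bis(benzyloxy)-5,6-dimethylbenzaldehyde
Product: 21 2,4-bis(benzyloxy)-5,6-dimethylbenzoic acid
Conditions: NaClO2, NaH2PO4, 2-methyl-2-butene, t-BuOH/H2O, rt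
Reagents that add atoms: sodium chlorite [Na+].[O-]Cl=O
Why: Pinnick oxidation as in step 4, with the scavenger again protecting the electron-rich ring from chlorination.

Step 14
Reactants: 21 2,4-bis(benzyloxy)-5,6-dimethylbenzoic acid; 19 (3S,4S)-8-(benzyloxy)-3-(hydroxymethyl)-6-methoxy-5-methyl-3,4-methano-3,4-dihydroisocoumarin
Product: 23 [(3S,4S)-8-(benzyloxy)-6-methoxy-5-methyl-1-oxo-3,4-methano-3,4-dihydroisocoumarin-3-yl]methyl 2,4-bis(benzyloxy)-5,6-dimethylbenzoate, via acid chloride 22 (not isolated)
Conditions: (COCl)2, DMF (cat.), CH2Cl2, 0 °C → rt, evaporate; then 19, Et3N, DMAP, CH2Cl2, 0 °C → rt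
Reagents that add atoms: none
Why: Acyl chloride formation followed by DMAP-catalysed acylation (nucleophilic catalysis) of the primary alcohol overcomes the hindrance of the 2,6-disubstituted acid under conditions too weakly basic to provoke acyl migration or lactone opening, and neither stereocentre is involved.

Step 15
Reactants: 23 [(3S,4S)-8-(benzyloxy)-6-methoxy-5-methyl-1-oxo-3,4-methano-3,4-dihydroisocoumarin-3-yl]methyl 2,4-bis(benzyloxy)-5,6-dimethylbenzoate
Product: 24 [(3R,4S)-8-(benzyloxy)-3-hydroxy-6-methoxy-4,5-dimethyl-1-oxo-3,4-dihydro-1H-isochromen-3-yl]methyl 2,4-bis(benzyloxy)-5,6-dimethylbenzoate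
Conditions: 2 M aq. HCl, 1,4-dioxane, 40 °C
Reagents that add atoms: water O
Why: Acid ring opening of an acylated cyclopropanol, in which the proton enters at the unsubstituted methylene (the least substituted carbon, the usual site under acid), the C3–CH2 bond breaks toward the O2-stabilised C3 cation (helped by the neighbouring ester carbonyl) and water adds, so C4 is untouched and keeps its configuration while the C3 hemiketal should settle by ring–chain equilibration as the 3R anomer with the hydroxyl trans to the C4 methyl, both pseudo-axial because the C5 methyl pushes the C4 methyl out of the ring plane.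

Step 16
Reactants: 24 [(3R,4S)-8-(benzyloxy)-3-hydroxy-6-methoxy-4,5-dimethyl-1-oxo-3,4-dihydro-1H-isochromen-3-yl]methyl 2,4-bis(benzyloxy)-5,6-dimethylbenzoate
Product: 25 [(3R,4S)-3,8-dihydroxy-6-methoxy-4,5-dimethyl-1-oxo-3,4-dihydro-1H-isochromen-3-yl]methyl 2,4-dihydroxy-5,6-dimethylbenzoate (CNP0072952.2)
Conditions: H2 (1 atm), Pd/C (10%), EtOAc, rt
Reagents that add atoms: none
Why: Catalytic hydrogenolysis cleaves the three aryl benzyl ethers under neutral conditions at room temperature, leaving the esters and the hemiketal intact and C4 unepimerised, since no other benzylic C–O bond is present.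

**Compound list**

1 | 4,5-dimethylresorcinol (4,5-dimethylbenzene-1,3-diol) | Cc1cc(O)cc(O)c1C | starting material
2 | N-[(2,4-dihydroxy-5,6-dimethylphenyl)methylidene]-N-methylmethanaminium chloride | C[N+](C)=Cc1c(O)cc(O)c(C)c1C.[Cl-] | intermediate
3 | 2,4-dihydroxy-5,6-dimethylbenzaldehyde | O=Cc1c(O)cc(O)c(C)c1C | intermediate
4 | 2-hydroxy-4-methoxy-5,6-dimethylbenzaldehyde | O=Cc1c(O)cc(OC)c(C)c1C | intermediate
5 | 2-(benzyloxy)-4-methoxy-5,6-dimethylbenzaldehyde | O=Cc1c(OCc2ccccc2)cc(OC)c(C)c1C | intermediate
6 | 2-(benzyloxy)-4-methoxy-5,6-dimethylbenzoic acid | OC(=O)c1c(OCc2ccccc2)cc(OC)c(C)c1C | intermediate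
7 | methyl 2-(benzyloxy)-4-methoxy-5,6-dimethylbenzoate | COC(=O)c1c(OCc2ccccc2)cc(OC)c(C)c1C | intermediate
8 | methyl glycolate | COC(=O)CO | starting material
9 | methyl 2-[(tert-butyldiphenylsilyl)oxy]acetate | COC(=O)CO[Si](c1ccccc1)(c1ccccc1)C(C)(C)C | intermediate
10 | 2-[(tert-butyldiphenylsilyl)oxy]-N-methoxy-N-methylacetamide | CON(C)C(=O)CO[Si](c1ccccc1)(c1ccccc1)C(C)(C)C | intermediate
11 | methyl 2-(benzyloxy)-6-(lithiomethyl)-4-methoxy-5-methylbenzoate | COC(=O)c1c(OCc2ccccc2)cc(OC)c(C)c1C[Li] | intermediate
12 | lithium alkoxide of the tetrahedral N-methoxy-N-methyl hemiaminal formed from 11 and 10 | COC(=O)c1c(OCc2ccccc2)cc(OC)c(C)c1CC(O[Li])(N(C)OC)CO[Si](c1ccccc1)(c1ccccc1)C(C)(C)C | intermediate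
13 | methyl 6-(benzyloxy)-2-{3-[(tert-butyldiphenylsilyl)oxy]-2-oxopropyl}-4-methoxy-3-methylbenzoate | COC(=O)c1c(OCc2ccccc2)cc(OC)c(C)c1CC(=O)CO[Si](c1ccccc1)(c1ccccc1)C(C)(C)C | intermediate
14 | 8-(benzyloxy)-3-{[(tert-butyldiphenylsilyl)oxy]methyl}-6-methoxy-5-methylisocoumarin | COc1cc(OCc2ccccc2)c2c(c1C)C=C(CO[Si](c1ccccc1)(c1ccccc1)C(C)(C)C)OC2=O | intermediate
15 | 8-(benzyloxy)-3-(hydroxymethyl)-6-methoxy-5-methylisocoumarin | COc1cc(OCc3ccccc3)c2c(c1C)C=C(CO)OC2=O | intermediate
16 | diiodomethane | ICI | starting material
17 | (iodomethyl)zinc alkoxide of 15 | COc1cc(OCc3ccccc3)c2c(c1C)C=C(CO[Zn]CI)OC2=O | intermediate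
18 | (iodomethyl)zinc alkoxide of 19 | COc1cc(OCc3ccccc3)c2c(c1C)[C@@H]4C[C@]4(CO[Zn]CI)OC2=O | intermediate
19 | (3S,4S)-8-(benzyloxy)-3-(hydroxymethyl)-6-methoxy-5-methyl-3,4-methano-3,4-dihydroisocoumarin [(1aS,7bS)-4-(benzyloxy)-1a-(hydroxymethyl)-6-methoxy-7-methyl-1a,7b-dihydrocyclopropa[c]isochromen-3(1H)-one] | COc1cc(OCc3ccccc3)c2c(c1C)[C@@H]4C[C@]4(CO)OC2=O | intermediate
20 | 2,4-bis(benzyloxy)-5,6-dimethylbenzaldehyde | O=Cc1c(OCc2ccccc2)cc(OCc2ccccc2)c(C)c1C | intermediate
21 | 2,4-bis(benzyloxy)-5,6-dimethylbenzoic acid | OC(=O)c1c(OCc2ccccc2)cc(OCc2ccccc2)c(C)c1C | intermediate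
22 | 2,4-bis(benzyloxy)-5,6-dimethylbenzoyl chloride | ClC(=O)c1c(OCc2ccccc2)cc(OCc2ccccc2)c(C)c1C | intermediate
23 | [(3S,4S)-8-(benzyloxy)-6-methoxy-5-methyl-1-oxo-3,4-methano-3,4-dihydroisocoumarin-3-yl]methyl 2,4-bis(benzyloxy)-5,6-dimethylbenzoate | COc1cc(OCc3ccccc3)c2c(c1C)[C@@H]4C[C@]4(COC(=O)c1c(OCc3ccccc3)cc(OCc3ccccc3)c(C)c1C)OC2=O | intermediate
24 | [(3R,4S)-8-(benzyloxy)-3-hydroxy-6-methoxy-4,5-dimethyl-1-oxo-3,4-dihydro-1H-isochromen-3-yl]methyl 2,4-bis(benzyloxy)-5,6-dimethylbenzoate | COc1cc(OCc3ccccc3)c2c(c1C)[C@H](C)[C@](O)(COC(=O)c1c(OCc3ccccc3)cc(OCc3ccccc3)c(C)c1C)OC2=O | intermediate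
25 | [(3R,4S)-3,8-dihydroxy-6-methoxy-4,5-dimethyl-1-oxo-3,4-dihydro-1H-isochromen-3-yl]methyl 2,4-dihydroxy-5,6-dimethylbenzoate | COc1cc(O)c2c(c1C)[C@H](C)[C@](O)(COC(=O)c1c(O)cc(O)c(C)c1C)OC2=O | target

**Step count**

Total: 16 steps. Longest linear sequence: 12 steps (steps 1–5, 8–11, 14–16).

**Steps most likely to fail**

Step 11 (labelled). The methylene transfer may proceed with weak facial discrimination, because the lactone carbonyl can hold zinc in competition with the boronate-bound alkoxide, so the cyclopropane would form with low enantiomeric purity. The fallback gives up reagent control and separates enantiomers by biocatalysis. It sets out from 15: hydroxyl-assisted, non-asymmetric methylenation with the more electrophilic carbenoid CF3CO2ZnCH2I (Et2Zn, CF3CO2H, CH2I2, CH2Cl2, 0 °C), a reagent type known for enol esters, should give the racemic cis-fused cyclopropane alcohol F1. Lipase-catalysed kinetic resolution (vinyl acetate, MTBE, rt) then acetylates one enantiomer. A lipase is selected by screening that acetylates the (3R,4R)-alcohol, giving the (3R,4R)-acetate F2 and leaving the (3S,4S)-alcohol untouched. That alcohol is 19, where the route resumes.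

Step 15. The C3 oxocarbenium ion may lose the C4 proton instead of taking up water (dehydration to the flat 4-methylisocoumarin). The open keto-acid form may also enolise and erode C4. The acylated cyclopropane may simply resist protonation at a temperature the benzyl ethers tolerate. The fallback replaces the proton by a metal electrophile and sets out from 23: Hg(OAc)2 in THF–H2O at rt, then aq. NaCl, should cleave the same C3–CH2 bond by attack at the unhindered methylene, the known mode for cyclopropanol derivatives. This gives the C4-(chloromercurio)methyl hemiketal F3. Radical demercuration with Bu3SnH (toluene, rt) replaces mercury by hydrogen and returns to the route at 24.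

Step 9. The enol-lactonisation may stall, and prolonged heating with acid may strip the silyl or the peri benzyl ether. The fallback closes the ring by cyclodehydration of a keto acid instead and sets out from 6: LiN(i-Pr)2 (2.2 equiv, THF, −78 → 0 °C) forms the carboxylate benzylic dianion, and acylation with 10 gives the keto acid F4. Ac2O/pyridine at rt, the classical dehydration of 2-(2-oxoalkyl)benzoic acids, then gives the isocoumarin and rejoins the route at 14.

**Further compounds**

F1 | step 11 | racemic 8-(benzyloxy)-3-(hydroxymethyl)-6-methoxy-5-methyl-3,4-methano-3,4-dihydroisocoumarin (both cis-fused enantiomers) | COc1cc(OCc3ccccc3)c2c(c1C)[C@@H]4C[C@]4(CO)OC2=O.COc1cc(OCc3ccccc3)c2c(c1C)[C@H]4C[C@@]4(CO)OC2=O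
F2 | step 11 | [(3R,4R)-8-(benzyloxy)-6-methoxy-5-methyl-1-oxo-3,4-methano-3,4-dihydroisocoumarin-3-yl]methyl acetate | COc1cc(OCc3ccccc3)c2c(c1C)[C@H]4C[C@@]4(COC(C)=O)OC2=O
F3 | step 15 | [(3R,4S)-8-(benzyloxy)-4-[(chloromercurio)methyl]-3-hydroxy-6-methoxy-5-methyl-1-oxo-3,4-dihydro-1H-isochromen-3-yl]methyl 2,4-bis(benzyloxy)-5,6-dimethylbenzoate | COc1cc(OCc3ccccc3)c2c(c1C)[C@H](C[Hg]Cl)[C@](O)(COC(=O)c1c(OCc3ccccc3)cc(OCc3ccccc3)c(C)c1C)OC2=O
F4 | step 9 | 6-(benzyloxy)-2-{3-[(tert-butyldiphenylsilyl)oxy]-2-oxopropyl}-4-methoxy-3-methylbenzoic acid | OC(=O)c1c(OCc2ccccc2)cc(OC)c(C)c1CC(=O)CO[Si](c1ccccc1)(c1ccccc1)C(C)(C)C
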